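## The problem

DMGF is an unsymmetrical biflavone. Two 5-hydroxy-7-methoxy-2-(4-hydroxyphenyl)chromen-4-one units are joined from C6 of one (unit 1) to C8 of the other (unit 2). The biaryl bond has four ortho substituents (5-OH and 7-OMe of unit 1, 7-OMe and the ring oxygen of unit 2), so a direct coupling of two flavone halves must form a very hindered bond and must distinguish C6 from C8 in both halves. There are no stereocentres; the only stereo element is the hindered axis, which the structure leaves undefined, so no centre has to control another. The racemic sp3 carbon in 16 to 18 disappears when ring A forms. Each unit carries one methyl ether (O7) beside two free phenols, so the phenols need a mask that leaves without touching the methyl ethers. Both 4-pyranone rings open with hot hydroxide or alkoxide, and the chelated 5-hydroxyls are the least reactive phenols. The enabling feature lies in unit 2: C8, C7(OMe), C6 and C5(O) form a four-carbon chain between C8a and C4a, which are C2 and C3 of a monocyclic 6-aryl-4-pyranone, and C3 is the nucleophilic carbon of that ring. If the chain hangs from pyranone C2 as a 3-methoxybut-2-enoic acid that already carries unit 1 on its C4, one bond from the acid carbon to pyranone C3 (C4a to C5) completes ring A with 7-OMe and 5-OH in place. The biaryl bond is then made early as an ordinary sp3–sp2 bond and becomes biaryl only on aromatisation.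

## Retrosynthesis

**22 from 21.** The three benzyl C–O bonds are cut last. Benzyl ethers survive the amide bases, the zinc reagent, catalytic acid and brief CF3CO2H used earlier, and hydrogenolysis removes them without touching the two methyl ethers. The forward step must leave the chromone C2=C3 bonds unreduced.

**21 from 18 (through 19 and 20).** The C4a–C5 bond of ring A of unit 2 is cut. The neighbouring cuts are the biaryl bond (a coupling at two di-ortho-substituted carbons) and the pyranone bonds of unit 2 (which leave the biaryl problem unsolved). Cutting C4a–C5 turns the axis into a benzylic sp3 carbon and ring A into an open acid on a simple pyranone. The forward step must activate the acid, remove the C8 proton and close only onto pyranone C3.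

**18 from 17 from 16.** The ester O–C bond and the enol ether O–CH3 bond are cut. A tert-butyl ester is chosen so that acid, not hydroxide, frees the carboxylic acid; the C8 proton is acidic and both pyranones are base-labile. The methyl enol ether comes from the β-keto ester 16 under equilibrating acid conditions, which should favour the conjugated E isomer with the ester cis to C8.

**16 from 13 and 14 (through 15).** The C7–C8 bond is cut: the lateral enolate of the 2-(arylmethyl)pyranone 13 is acylated by tert-butyl malonyl chloride 15, made from the half ester 14. Building the pyranone before the keto ester locks the C8a carbonyl in the ring, so the keto ester cannot lactonise to a 2-pyranone as an open-chain polyketide would. The forward step needs C-acylation over O-acylation.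

**13 from 9 and 11 (through 12); 11 from 10.** The pyranone is opened at O1–C2 to the triketone 12, which is cut between C8a and C4a into the Weinreb amide 9 and the dianion of diketone 11. The amide is preferred to the ester 8 because the arylacetyl α-hydrogens are acidic and the dianion is a strong base. Diketone 11 is a Claisen product of ketone 10.

**9 from 8 from 5 and 6 (through 7).** The aryl–CH2 bond at C6 of unit 1 is cut: a palladium-catalysed coupling of iodide 5 with the Reformatsky reagent 7 of ethyl bromoacetate 6. This is where the future biaryl bond is made, as an sp2–sp3 bond to a small zinc enolate.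

**5 from 4, 3, 2 and 1.** Only C–O and C–I bonds are cut. The order is fixed by the iodination: the 5-OH must be free to send iodine to C6, so O7 is methylated and O4' benzylated first and O5 benzylated last.

## Roads not taken

**Alternative 1: biomimetic 2-pyranone to phloroglucinol recyclisation.** The cut is the C4a–C5 bond of ring A of unit 1. Mg(OMe)2 in methanol would open the lactone of 2-pyranone A2, and the methylene freed between two ketones (C4a) would attack the new ester carbon (C5) to give chalcone A1.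
- Merits: the ring-forming event has close models in magnesium-templated Claisen cyclisations of triketo esters, so it rests on firmer precedent than the chosen key step, and the unit 2 flavone is carried intact.
- Weak points: A1 has two free ortho hydroxyls, and closing the chromone through the wrong one gives the 8,8-linked isomer; only a steric bias separates them. The open chain can also close by aldol onto a ketone, and the enone is a Michael acceptor for methoxide. A2 itself needs a carbon–carbon bond at the hindered C8 of a flavone.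
- Comparison: A1 is a chalcone that still needs oxidative ring closure and deprotection. Against the better precedent of this road, the chosen plan sets a key-step product 21 that is already a biflavone with the linkage fixed by construction and one step from the target.

**Alternative 2: double intramolecular ester Wittig.** Both C2–C3 double bonds are cut. Heating the bis(acylphosphorane) diester A4 would close both pyranone rings at once and give A3.
- Merits: the acylphosphorane–aryl ester Wittig closure to chromones is established, both heterocycles form in one operation, and there is no new-method risk.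
- Weak points: the tetra-ortho-substituted, unsymmetrical biaryl bond must exist before the key step, so the hardest bond is moved into an earlier cross-coupling of two differently substituted phloroglucinol rings. A4 needs two acyl ylides and two esters placed regioselectively on that biaryl. A3 still needs both 5-methyl ethers cleaved selectively beside the benzyl ethers.
- Comparison: this road is safer at its key step. The chosen plan avoids any hindered biaryl coupling and has the 5-hydroxyl of unit 2 free as formed.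

**Alternative 3: diazoketone and ynol ether benzannulation.** Three bonds of ring A of unit 1 are cut (C5–C6, C7–C8, C4a–C5). Wolff rearrangement of diazoketone A6 would give pyranylketene A8, which adds to the methoxyalkyne A7; ring opening and six-electron closure onto pyranone C3 would give A5.
- Merits: it is the most convergent of the four, joining two halves of similar size in the key step. The biaryl bond arises from an alkyne carbon, the orientation of ynol ether addition is well defined, and A5 is one step from the target. In convergence it is better than the chosen plan, which is linear over twelve steps.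
- Weak points: A7 is a methoxyalkyne on a di-ortho-substituted flavone carbon, which is hard to make and to keep. Both partners are strong chromophores if the Wolff step is run photochemically, and the intermolecular cycloaddition at a hindered alkyne must outrun other fates of A8.
- Comparison: the chosen plan sets against the convergence an intramolecular one-bond closure from the stable acid 18 under mild ionic conditions, with the same final electrocyclic logic.

Key step: step 12

Assumption: the target is drawn without a descriptor for the C6–C8 biaryl axis, so the axis is made as the racemate and no resolution is planned.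

## Route

Step 1
Reactants: 1 apigenin
Product: 2 genkwanin (5-hydroxy-2-(4-hydroxyphenyl)-7-methoxy-4H-chromen-4-one)
Conditions: MeI (1.05 equiv), K2CO3 (1.1 equiv), DMF, rt
Reagents that add atoms: iodomethane, CI
Why: Williamson etherification; the 7-OH is the most acidic phenol of apigenin and the 5-OH is held in a hydrogen bond to C4=O, so one equivalent of iodomethane should give mainly 2, with any 7,4'-dimethyl ether removed by crystallisation.

Step 2
Reactants: 2 genkwanin
Product: 3 2-[4-(benzyloxy)phenyl]-5-hydroxy-7-methoxy-4H-chromen-4-one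
Conditions: BnBr, K2CO3, acetone, reflux
Reagents that add atoms: benzyl bromide, BrCc1ccccc1
Why: Williamson etherification of the only non-chelated phenol; the 5-OH stays free under carbonate in acetone, which step 3 needs.

Step 3
Reactants: 3 2-[4-(benzyloxy)phenyl]-5-hydroxy-7-methoxy-4H-chromen-4-one
Product: 4 2-[4-(benzyloxy)phenyl]-5-hydroxy-6-iodo-7-methoxy-4H-chromen-4-one
Conditions: BnMe3N(ICl2) (1.05 equiv), CaCO3, CH2Cl2/MeOH, rt
Reagents that add atoms: benzyltrimethylammonium dichloroiodate, C[N+](C)(C)Cc1ccccc1.Cl[I-]Cl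
Why: Electrophilic aromatic iodination; in 5-hydroxy-7-alkoxyflavones this reagent enters ortho to the free 5-OH, at C6, and ring B is deactivated by the chromone.

Step 4
Reactants: 4 2-[4-(benzyloxy)phenyl]-5-hydroxy-6-iodo-7-methoxy-4H-chromen-4-one
Product: 5 5-(benzyloxy)-2-[4-(benzyloxy)phenyl]-6-iodo-7-methoxy-4H-chromen-4-one
Conditions: BnBr, K2CO3, DMF, 60 °C
Reagents that add atoms: benzyl bromide, BrCc1ccccc1
Why: Williamson etherification of the chelated 5-OH under more forcing conditions; the benzyl group shields the phenol from the bases of steps 5 to 9 and leaves with the other two in step 13.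

Step 5
Reactants: 5 5-(benzyloxy)-2-[4-(benzyloxy)phenyl]-6-iodo-7-methoxy-4H-chromen-4-one; 6 ethyl bromoacetate
Product: 8 ethyl 2-{5-(benzyloxy)-2-[4-(benzyloxy)phenyl]-7-methoxy-4-oxo-4H-chromen-6-yl}acetate, via Reformatsky reagent 7 (not isolated)
Conditions: Zn dust (Me3SiCl-activated), THF, 40 °C; then 5, Pd2(dba)3 (2.5 mol %), XPhos (10 mol %), THF, 65 °C
Reagents that add atoms: none
Why: Palladium-catalysed coupling of an aryl iodide with a Reformatsky reagent (Negishi-type α-arylation of an ester): oxidative addition of 5 to zerovalent palladium, transmetalation from zinc and reductive elimination. The bulky biarylphosphine is chosen because both ortho positions are substituted, and the neutral zinc enolate leaves the chromone untouched.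

Step 6
Reactants: 8 ethyl 2-{5-(benzyloxy)-2-[4-(benzyloxy)phenyl]-7-methoxy-4-oxo-4H-chromen-6-yl}acetate
Product: 9 2-{5-(benzyloxy)-2-[4-(benzyloxy)phenyl]-7-methoxy-4-oxo-4H-chromen-6-yl}-N-methoxy-N-methylacetamide
Conditions: MeNH(OMe)·HCl (1.5 equiv), iPrMgCl (3.0 equiv), THF, −20 °C
Reagents that add atoms: N,O-dimethylhydroxylamine hydrochloride, CNOC.Cl
Why: Aminolysis of the ester by the chloromagnesium amide of N,O-dimethylhydroxylamine (Weinreb amide synthesis); the amide suits step 8 better than the ester because its adduct is held as a chelate and its α-hydrogens are less acidic.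

Step 7
Reactants: 10 4'-(benzyloxy)acetophenone
Product: 11 1-[4-(benzyloxy)phenyl]butane-1,3-dione
Conditions: NaH (2.2 equiv), EtOAc (3 equiv), THF, reflux; aq. HCl
Reagents that add atoms: ethyl acetate, CCOC(C)=O
Why: Crossed Claisen condensation of the ketone enolate with ethyl acetate, driven by deprotonation of the 1,3-diketone.

Step 8
Reactants: 11 1-[4-(benzyloxy)phenyl]butane-1,3-dione; 9 2-{5-(benzyloxy)-2-[4-(benzyloxy)phenyl]-7-methoxy-4-oxo-4H-chromen-6-yl}-N-methoxy-N-methylacetamide
Product: 13 5-(benzyloxy)-2-[4-(benzyloxy)phenyl]-6-({6-[4-(benzyloxy)phenyl]-4-oxo-4H-pyran-2-yl}methyl)-7-methoxy-4H-chromen-4-one, via triketone 12 (not isolated)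
Conditions: 11 (2 equiv), LiN(iPr)2 (4.2 equiv), THF, −78 to 0 °C; 9, −78 to 0 °C; AcOH; then TsOH·H2O (0.2 equiv), toluene, 80 °C
Reagents that add atoms: none
Why: Acylation of the dilithio dianion of a 1,3-diketone at its terminal carbon by a Weinreb amide, then acid-catalysed cyclodehydration of the 1,3,5-triketone to the 4-pyranone. Excess dianion absorbs proton transfer from the benzylic CH2 of 9, and the acid medium steers 12 to the pyranone and away from base-induced aldol closure to a resorcinol.

Step 9
Reactants: 13 5-(benzyloxy)-2-[4-(benzyloxy)phenyl]-6-({6-[4-(benzyloxy)phenyl]-4-oxo-4H-pyran-2-yl}methyl)-7-methoxy-4H-chromen-4-one; 14 3-tert-butoxy-3-oxopropanoic acid (mono-tert-butyl malonate)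
Product: 16 racemic tert-butyl 4-{5-(benzyloxy)-2-[4-(benzyloxy)phenyl]-7-methoxy-4-oxo-4H-chromen-6-yl}-4-{6-[4-(benzyloxy)phenyl]-4-oxo-4H-pyran-2-yl}-3-oxobutanoate, via tert-butyl malonyl chloride 15 (not isolated)
Conditions: 14, 1-chloro-N,N,2-trimethylprop-1-en-1-amine, CH2Cl2, 0 °C; separately 13, LiN(SiMe3)2 (2.2 equiv), THF, −78 °C; add the solution of 15, −78 to −40 °C; AcOH
Reagents that add atoms: none
Why: C-Acylation of the lateral (vinylogous) lithium enolate of a 2-alkyl-4-pyranone by an acid chloride; the second equivalent of base either turns 15 into tert-butoxycarbonylketene, which the enolate adds to, or deprotonates the product, so both paths end at the enolate of 16. The new stereocentre forms racemic and is erased in step 12; with the pyranone already closed the keto ester cannot lactonise to a 2-pyranone.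

Step 10
Reactants: 16 racemic tert-butyl 4-{5-(benzyloxy)-2-[4-(benzyloxy)phenyl]-7-methoxy-4-oxo-4H-chromen-6-yl}-4-{6-[4-(benzyloxy)phenyl]-4-oxo-4H-pyran-2-yl}-3-oxobutanoate
Product: 17 racemic tert-butyl (E)-4-{5-(benzyloxy)-2-[4-(benzyloxy)phenyl]-7-methoxy-4-oxo-4H-chromen-6-yl}-4-{6-[4-(benzyloxy)phenyl]-4-oxo-4H-pyran-2-yl}-3-methoxybut-2-enoate
Conditions: HC(OMe)3, MeOH, TsOH·H2O (0.2 equiv), 40 °C
Reagents that add atoms: trimethyl orthoformate, COC(OC)OC
Why: Acid-catalysed enol ether formation from a β-keto ester with trimethyl orthoformate (ketal, then loss of methanol); under equilibrating conditions the conjugated (E)-3-methoxy-2-enoate, with the ester cis to the substituted carbon as the ring closure needs, should be favoured. The tert-butyl ester resists transesterification and catalytic acid.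

Step 11
Reactants: 17 racemic tert-butyl (E)-4-{5-(benzyloxy)-2-[4-(benzyloxy)phenyl]-7-methoxy-4-oxo-4H-chromen-6-yl}-4-{6-[4-(benzyloxy)phenyl]-4-oxo-4H-pyran-2-yl}-3-methoxybut-2-enoate
Product: 18 racemic (E)-4-{5-(benzyloxy)-2-[4-(benzyloxy)phenyl]-7-methoxy-4-oxo-4H-chromen-6-yl}-4-{6-[4-(benzyloxy)phenyl]-4-oxo-4H-pyran-2-yl}-3-methoxybut-2-enoic acid
Conditions: CF3CO2H/CH2Cl2 (1:4), 0 °C to rt, short reaction time
Reagents that add atoms: none
Why: Acidolysis of the tert-butyl ester with loss of 2-methylpropene; no hydroxide is used, so the acidic C4–H and the two pyranone rings are spared, and the protonated chromone ring is deactivated toward tert-butylation.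

Step 12
Reactants: 18 racemic (E)-4-{5-(benzyloxy)-2-[4-(benzyloxy)phenyl]-7-methoxy-4-oxo-4H-chromen-6-yl}-4-{6-[4-(benzyloxy)phenyl]-4-oxo-4H-pyran-2-yl}-3-methoxybut-2-enoic acid
Product: 21 5-(benzyloxy)-2-[4-(benzyloxy)phenyl]-6-{2-[4-(benzyloxy)phenyl]-5-hydroxy-7-methoxy-4-oxo-4H-chromen-8-yl}-7-methoxy-4H-chromen-4-one, via mixed trifluoroacetic anhydride 19 (not isolated), via dienylketene 20 (not isolated)
Conditions: (CF3CO)2O (1.3 equiv), Et3N (3 equiv), CH2Cl2, 0 °C to rt; then MeOH, aq. NaHCO3
Reagents that add atoms: none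
Why: Proposed new method: the carboxylate of 18 is acylated by (CF3CO)2O to the mixed anhydride 19, whose C4–H (C8 of unit 2) is benzylic and vinylogous to both the anhydride and the pyranone carbonyl, so Et3N removes it and trifluoroacetate leaves in a 1,4-elimination that gives dienylketene 20. The ketene C=C, the C7=C8 enol ether bond and the pyranone C8a=C4a bond form a hexatriene that closes by thermal disrotatory six-electron electrocyclisation between the ketene carbon (C5) and pyranone C3 (C4a); enolisation of the cyclohexadienone gives the hydrogen-bonded 5-hydroxyl and aromatic ring A of unit 2 with 7-OMe in place. The closest known reactions are Stobbe-type cyclisations of 4-arylbut-3-enoic acids with anhydrides to 1-naphthols and the last electrocyclic stage of the Danheiser benzannulation; closure onto C3 of a 4-pyranone has not been shown. No stereocentre is created: the racemic sp3 carbon of 18 becomes aromatic and the biaryl axis forms as the racemate. The step needs closure at pyranone C3 only, which the substrate secures because both ortho positions of the flavonyl group are substituted, the pyranone oxygen cannot reach the acyl carbon, and C3 is the only carbon that gives a six-membered ring; direct attack of the C3-nucleophilic dienolate on the anhydride would form the same bond and product. Only the E isomer of 20, with the ketene arm cis to the pyranone, can close, and the other isomer can return to it by reversible addition of trifluoroacetate.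

Step 13
Reactants: 21 5-(benzyloxy)-2-[4-(benzyloxy)phenyl]-6-{2-[4-(benzyloxy)phenyl]-5-hydroxy-7-methoxy-4-oxo-4H-chromen-8-yl}-7-methoxy-4H-chromen-4-one
Product: 22 DMGF (5-hydroxy-6-[5-hydroxy-2-(4-hydroxyphenyl)-7-methoxy-4-oxo-4H-chromen-8-yl]-2-(4-hydroxyphenyl)-7-methoxy-4H-chromen-4-one)
Conditions: H2 (1 atm), 10% Pd/C, THF/MeOH, rt
Reagents that add atoms: none
Why: Hydrogenolysis of the three aryl benzyl ethers on palladium; the methyl ethers stay, and the chromone C2=C3 bonds of flavones should not be reduced at one atmosphere.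

## Compound list

1 | apigenin | O=c1cc(-c2ccc(O)cc2)oc2cc(O)cc(O)c12 | starting material
2 | genkwanin, 5-hydroxy-2-(4-hydroxyphenyl)-7-methoxy-4H-chromen-4-one | COc1cc(O)c2c(=O)cc(-c3ccc(O)cc3)oc2c1 | intermediate
3 | 2-[4-(benzyloxy)phenyl]-5-hydroxy-7-methoxy-4H-chromen-4-one | COc1cc(O)c2c(=O)cc(-c3ccc(OCc4ccccc4)cc3)oc2c1 | intermediate
4 | 2-[4-(benzyloxy)phenyl]-5-hydroxy-6-iodo-7-methoxy-4H-chromen-4-one | COc1cc2oc(-c3ccc(OCc4ccccc4)cc3)cc(=O)c2c(O)c1I | intermediate
5 | 5-(benzyloxy)-2-[4-(benzyloxy)phenyl]-6-iodo-7-methoxy-4H-chromen-4-one | COc1cc2oc(-c3ccc(OCc4ccccc4)cc3)cc(=O)c2c(OCc2ccccc2)c1I | intermediate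
6 | ethyl bromoacetate | CCOC(=O)CBr | starting material
7 | bromo(2-ethoxy-2-oxoethyl)zinc (Reformatsky reagent, not isolated) | CCOC(=O)C[Zn]Br | intermediate
8 | ethyl 2-{5-(benzyloxy)-2-[4-(benzyloxy)phenyl]-7-methoxy-4-oxo-4H-chromen-6-yl}acetate | CCOC(=O)Cc1c(OC)cc2oc(-c3ccc(OCc4ccccc4)cc3)cc(=O)c2c1OCc1ccccc1 | intermediate
9 | 2-{5-(benzyloxy)-2-[4-(benzyloxy)phenyl]-7-methoxy-4-oxo-4H-chromen-6-yl}-N-methoxy-N-methylacetamide | CON(C)C(=O)Cc1c(OC)cc2oc(-c3ccc(OCc4ccccc4)cc3)cc(=O)c2c1OCc1ccccc1 | intermediate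
10 | 4'-(benzyloxy)acetophenone | CC(=O)c1ccc(OCc2ccccc2)cc1 | starting material
11 | 1-[4-(benzyloxy)phenyl]butane-1,3-dione | CC(=O)CC(=O)c1ccc(OCc2ccccc2)cc1 | intermediate
12 | 1-[4-(benzyloxy)phenyl]-6-{5-(benzyloxy)-2-[4-(benzyloxy)phenyl]-7-methoxy-4-oxo-4H-chromen-6-yl}hexane-1,3,5-trione (not isolated) | O=C(Cc1c(OC)cc2oc(-c3ccc(OCc4ccccc4)cc3)cc(=O)c2c1OCc1ccccc1)CC(=O)CC(=O)c1ccc(OCc2ccccc2)cc1 | intermediate
13 | 5-(benzyloxy)-2-[4-(benzyloxy)phenyl]-6-({6-[4-(benzyloxy)phenyl]-4-oxo-4H-pyran-2-yl}methyl)-7-methoxy-4H-chromen-4-one | O=c1cc(-c2ccc(OCc3ccccc3)cc2)oc(Cc2c(OC)cc3oc(-c4ccc(OCc5ccccc5)cc4)cc(=O)c3c2OCc2ccccc2)c1 | intermediate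
14 | 3-tert-butoxy-3-oxopropanoic acid (mono-tert-butyl malonate) | CC(C)(C)OC(=O)CC(=O)O | starting material
15 | tert-butyl 3-chloro-3-oxopropanoate (tert-butyl malonyl chloride, not isolated) | CC(C)(C)OC(=O)CC(=O)Cl | intermediate
16 | racemic tert-butyl 4-{5-(benzyloxy)-2-[4-(benzyloxy)phenyl]-7-methoxy-4-oxo-4H-chromen-6-yl}-4-{6-[4-(benzyloxy)phenyl]-4-oxo-4H-pyran-2-yl}-3-oxobutanoate | CC(C)(C)OC(=O)CC(=O)C(c1cc(=O)cc(-c2ccc(OCc3ccccc3)cc2)o1)c1c(OC)cc2oc(-c3ccc(OCc4ccccc4)cc3)cc(=O)c2c1OCc1ccccc1 | intermediate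
17 | racemic tert-butyl (E)-4-{5-(benzyloxy)-2-[4-(benzyloxy)phenyl]-7-methoxy-4-oxo-4H-chromen-6-yl}-4-{6-[4-(benzyloxy)phenyl]-4-oxo-4H-pyran-2-yl}-3-methoxybut-2-enoate | CC(C)(C)OC(=O)/C=C(/OC)C(c1cc(=O)cc(-c2ccc(OCc3ccccc3)cc2)o1)c1c(OC)cc2oc(-c3ccc(OCc4ccccc4)cc3)cc(=O)c2c1OCc1ccccc1 | intermediate
18 | racemic (E)-4-{5-(benzyloxy)-2-[4-(benzyloxy)phenyl]-7-methoxy-4-oxo-4H-chromen-6-yl}-4-{6-[4-(benzyloxy)phenyl]-4-oxo-4H-pyran-2-yl}-3-methoxybut-2-enoic acid | OC(=O)/C=C(/OC)C(c1cc(=O)cc(-c2ccc(OCc3ccccc3)cc2)o1)c1c(OC)cc2oc(-c3ccc(OCc4ccccc4)cc3)cc(=O)c2c1OCc1ccccc1 | intermediate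
19 | mixed anhydride of 18 with trifluoroacetic acid (not isolated) | O=C(OC(=O)C(F)(F)F)/C=C(/OC)C(c1cc(=O)cc(-c2ccc(OCc3ccccc3)cc2)o1)c1c(OC)cc2oc(-c3ccc(OCc4ccccc4)cc3)cc(=O)c2c1OCc1ccccc1 | intermediate
20 | (E)-4-{5-(benzyloxy)-2-[4-(benzyloxy)phenyl]-7-methoxy-4-oxo-4H-chromen-6-yl}-4-{6-[4-(benzyloxy)phenyl]-4-oxo-4H-pyran-2-yl}-3-methoxybuta-1,3-dien-1-one (dienylketene, ketene arm cis to the pyranone, not isolated) | O=C=C/C(OC)=C(\c1cc(=O)cc(-c2ccc(OCc3ccccc3)cc2)o1)c1c(OC)cc2oc(-c3ccc(OCc4ccccc4)cc3)cc(=O)c2c1OCc1ccccc1 | intermediate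
21 | 5-(benzyloxy)-2-[4-(benzyloxy)phenyl]-6-{2-[4-(benzyloxy)phenyl]-5-hydroxy-7-methoxy-4-oxo-4H-chromen-8-yl}-7-methoxy-4H-chromen-4-one (racemic axis) | COc1cc(O)c2c(=O)cc(-c3ccc(OCc4ccccc4)cc3)oc2c1-c1c(OC)cc2oc(-c3ccc(OCc4ccccc4)cc3)cc(=O)c2c1OCc1ccccc1 | intermediate
22 | DMGF, 5-hydroxy-6-[5-hydroxy-2-(4-hydroxyphenyl)-7-methoxy-4-oxo-4H-chromen-8-yl]-2-(4-hydroxyphenyl)-7-methoxy-4H-chromen-4-one (racemic axis) | COc1cc2oc(-c3ccc(O)cc3)cc(=O)c2c(O)c1-c1c(OC)cc(O)c2c(=O)cc(-c3ccc(O)cc3)oc12 | target

## Step count and risk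

Total step count: 13. Longest linear sequence: 12 steps, from apigenin 1 to 22 (steps 1 to 6 and 8 to 13); step 7 is a one-step side branch.

**Step 12 (key step, proposed new method).** The ketene 20 may be captured intermolecularly, the mixed anhydride may be acylated at oxygen, or the pyranone C3 may fail to engage, so that ring A does not close. The fallback is the known Suzuki–Miyaura union of two flavone halves. It sets out from 3 and 5 and returns at 22. Benzylation of 3 (BnBr, K2CO3, DMF) gives 5-(benzyloxy)-2-[4-(benzyloxy)phenyl]-7-methoxy-4H-chromen-4-one F1. With the 5-oxygen alkylated, iodination (iodine, CF3CO2Ag, CH2Cl2) enters at C8 and gives 5-(benzyloxy)-2-[4-(benzyloxy)phenyl]-8-iodo-7-methoxy-4H-chromen-4-one F2. Miyaura borylation (B2pin2, Pd2(dba)3, XPhos, KOAc, dioxane, 90 °C) gives the 8-(4,4,5,5-tetramethyl-1,3,2-dioxaborolan-2-yl)flavone F3. Coupling of F3 with 5 (Pd(OAc)2, SPhos, K3PO4, toluene/water, 100 °C) gives tetra-O-benzyl DMGF F4, and hydrogenolysis as in step 13 gives 22. This route pays with a coupling at two di-ortho-substituted carbons, which the main route avoids.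

**Step 5.** Transmetalation and reductive elimination at the di-ortho-substituted aryl–palladium may be slow, so that protodeiodination or homocoupling of the zinc enolate takes over. The fallback sets out from 5 and returns at 9. Stille coupling with allyltributylstannane (Pd(PPh3)4, toluene, 100 °C) gives 6-allyl-5-(benzyloxy)-2-[4-(benzyloxy)phenyl]-7-methoxy-4H-chromen-4-one F5. Oxidative cleavage (OsO4 cat., NaIO4, 2,6-lutidine, dioxane/water) gives the arylacetaldehyde F6, and Pinnick oxidation (NaClO2, NaH2PO4, 2-methyl-2-butene) gives the arylacetic acid F7. Activation with 1,1'-carbonyldiimidazole and MeNH(OMe)·HCl then gives 9.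

**Step 9.** The dienolate of 13 may be acylated at the pyranone oxygen, or the ketene formed from 15 may oligomerise before it is captured. The fallback sets out from 13 and returns at 16. Carboxylation of the lateral enolate (LiN(SiMe3)2, THF, −78 °C, then CO2) gives 2-{5-(benzyloxy)-2-[4-(benzyloxy)phenyl]-7-methoxy-4-oxo-4H-chromen-6-yl}-2-{6-[4-(benzyloxy)phenyl]-4-oxo-4H-pyran-2-yl}acetic acid F8. F8 is kept cold because it can decarboxylate. Activation with 1,1'-carbonyldiimidazole and reaction with the magnesium salt of 14 (from 14 and Mg(OEt)2, Masamune–Brooks chain extension under near-neutral conditions) gives 16.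

**Step 10.** Ketal formation at the hindered ketone may be slow, the tert-butyl group may be lost under the acid, or the enol ether may form toward C4 instead of C2. The C4 isomer would still give ketene 20 in step 12 by ordinary α-deprotonation of its anhydride. The fallback sets out from 16 and returns at 17. Enol tosylation (TsCl, N-methylimidazole, Et3N, CH2Cl2, 0 °C) gives tert-butyl (E)-4-{5-(benzyloxy)-2-[4-(benzyloxy)phenyl]-7-methoxy-4-oxo-4H-chromen-6-yl}-4-{6-[4-(benzyloxy)phenyl]-4-oxo-4H-pyran-2-yl}-3-(tosyloxy)but-2-enoate F9. Addition–elimination with NaOMe in MeOH/THF at 0 °C replaces the tosylate by methoxide and gives 17.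

## Further compounds

F1 | step 12 | 5-(benzyloxy)-2-[4-(benzyloxy)phenyl]-7-methoxy-4H-chromen-4-one | COc1cc(OCc2ccccc2)c2c(=O)cc(-c3ccc(OCc4ccccc4)cc3)oc2c1
F2 | step 12 | 5-(benzyloxy)-2-[4-(benzyloxy)phenyl]-8-iodo-7-methoxy-4H-chromen-4-one | COc1cc(OCc2ccccc2)c2c(=O)cc(-c3ccc(OCc4ccccc4)cc3)oc2c1I
F3 | step 12 | 5-(benzyloxy)-2-[4-(benzyloxy)phenyl]-7-methoxy-8-(4,4,5,5-tetramethyl-1,3,2-dioxaborolan-2-yl)-4H-chromen-4-one | COc1cc(OCc2ccccc2)c2c(=O)cc(-c3ccc(OCc4ccccc4)cc3)oc2c1B1OC(C)(C)C(C)(C)O1
F4 | step 12 | tetra-O-benzyl DMGF, 5-(benzyloxy)-6-{5-(benzyloxy)-2-[4-(benzyloxy)phenyl]-7-methoxy-4-oxo-4H-chromen-8-yl}-2-[4-(benzyloxy)phenyl]-7-methoxy-4H-chromen-4-one | COc1cc(OCc2ccccc2)c2c(=O)cc(-c3ccc(OCc4ccccc4)cc3)oc2c1-c1c(OC)cc2oc(-c3ccc(OCc4ccccc4)cc3)cc(=O)c2c1OCc1ccccc1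
F5 | step 5 | 6-allyl-5-(benzyloxy)-2-[4-(benzyloxy)phenyl]-7-methoxy-4H-chromen-4-one | C=CCc1c(OC)cc2oc(-c3ccc(OCc4ccccc4)cc3)cc(=O)c2c1OCc1ccccc1
F6 | step 5 | 2-{5-(benzyloxy)-2-[4-(benzyloxy)phenyl]-7-methoxy-4-oxo-4H-chromen-6-yl}acetaldehyde | O=CCc1c(OC)cc2oc(-c3ccc(OCc4ccccc4)cc3)cc(=O)c2c1OCc1ccccc1
F7 | step 5 | 2-{5-(benzyloxy)-2-[4-(benzyloxy)phenyl]-7-methoxy-4-oxo-4H-chromen-6-yl}acetic acid | OC(=O)Cc1c(OC)cc2oc(-c3ccc(OCc4ccccc4)cc3)cc(=O)c2c1OCc1ccccc1
F8 | step 9 | racemic 2-{5-(benzyloxy)-2-[4-(benzyloxy)phenyl]-7-methoxy-4-oxo-4H-chromen-6-yl}-2-{6-[4-(benzyloxy)phenyl]-4-oxo-4H-pyran-2-yl}acetic acid | OC(=O)C(c1cc(=O)cc(-c2ccc(OCc3ccccc3)cc2)o1)c1c(OC)cc2oc(-c3ccc(OCc4ccccc4)cc3)cc(=O)c2c1OCc1ccccc1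
F9 | step 10 | racemic tert-butyl (E)-4-{5-(benzyloxy)-2-[4-(benzyloxy)phenyl]-7-methoxy-4-oxo-4H-chromen-6-yl}-4-{6-[4-(benzyloxy)phenyl]-4-oxo-4H-pyran-2-yl}-3-(tosyloxy)but-2-enoate | CC(C)(C)OC(=O)/C=C(/OS(=O)(=O)c1ccc(C)cc1)C(c1cc(=O)cc(-c2ccc(OCc3ccccc3)cc2)o1)c1c(OC)cc2oc(-c3ccc(OCc4ccccc4)cc3)cc(=O)c2c1OCc1ccccc1
A1 | alternative 1 | (E)-1-{3-[5-(benzyloxy)-2-(4-(benzyloxy)phenyl)-7-methoxy-4-oxo-4H-chromen-8-yl]-2,6-dihydroxy-4-methoxyphenyl}-3-[4-(benzyloxy)phenyl]prop-2-en-1-one | O=C(/C=C/c1ccc(OCc2ccccc2)cc1)c1c(O)cc(OC)c(-c2c(OC)cc(OCc3ccccc3)c3c(=O)cc(-c4ccc(OCc5ccccc5)cc4)oc23)c1O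
A2 | alternative 1 | 6-{(E)-4-[4-(benzyloxy)phenyl]-2-oxobut-3-en-1-yl}-3-{5-(benzyloxy)-2-[4-(benzyloxy)phenyl]-7-methoxy-4-oxo-4H-chromen-8-yl}-4-methoxy-2H-pyran-2-one | O=C(/C=C/c1ccc(OCc2ccccc2)cc1)Cc1cc(OC)c(-c2c(OC)cc(OCc3ccccc3)c3c(=O)cc(-c4ccc(OCc5ccccc5)cc4)oc23)c(=O)o1
A3 | alternative 2 | 5,5''-di-O-methyl-4',4'''-di-O-benzyl DMGF | COc1cc2oc(-c3ccc(OCc4ccccc4)cc3)cc(=O)c2c(OC)c1-c1c(OC)cc(OC)c2c(=O)cc(-c3ccc(OCc4ccccc4)cc3)oc12
A4 | alternative 2 | biaryl bis(acylphosphorane) bis(4-benzyloxybenzoate): each future ring A carries a C(=O)CH=PPh3 group at C4a and a 4-(benzyloxy)benzoyloxy group at C8a | COc1cc(OC(=O)c2ccc(OCc3ccccc3)cc2)c(C(=O)C=P(c2ccccc2)(c2ccccc2)c2ccccc2)c(OC)c1-c1c(OC)cc(OC)c(C(=O)C=P(c2ccccc2)(c2ccccc2)c2ccccc2)c1OC(=O)c1ccc(OCc2ccccc2)cc1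
A5 | alternative 3 | tri-O-benzyl DMGF with free 5-OH in unit 1 | COc1cc2oc(-c3ccc(OCc4ccccc4)cc3)cc(=O)c2c(O)c1-c1c(OC)cc(OCc2ccccc2)c2c(=O)cc(-c3ccc(OCc4ccccc4)cc3)oc12
A6 | alternative 3 | 6-[4-(benzyloxy)phenyl]-2-(2-diazoacetyl)-4H-pyran-4-one | [N-]=[N+]=CC(=O)c1cc(=O)cc(-c2ccc(OCc3ccccc3)cc2)o1
A7 | alternative 3 | 5-(benzyloxy)-2-[4-(benzyloxy)phenyl]-7-methoxy-8-(methoxyethynyl)-4H-chromen-4-one | COC#Cc1c(OC)cc(OCc2ccccc2)c2c(=O)cc(-c3ccc(OCc4ccccc4)cc3)oc12
A8 | alternative 3 | 2-{6-[4-(benzyloxy)phenyl]-4-oxo-4H-pyran-2-yl}ethen-1-one (pyranylketene) | O=C=Cc1cc(=O)cc(-c2ccc(OCc3ccccc3)cc2)o1
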